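**Plan**

- Retrosynthesis: the two C–C bonds of the bridging CH2 are cut first (trione C6–CH2 and CH2–chromene C6). This gives an acetyl trione, the 8-hexanoyl-5,7-dihydroxychromene and a one-carbon iminium unit.
- The trione ring is then cut between C2 (acetyl-bearing) and C3 (the enol carbon beside the quaternary C4). C3 is recast as the lactone carbonyl of a 3,3-disubstituted 6-(2-oxopropyl)-2H-pyran-2,4(3H)-dione, whose ring bond O1–C2 is not in the target. The acetyl C–C bond and the C3–geranyl bond are cut last, back to 4-hydroxy-3,6-dimethyl-2-pyrone.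
- Enabling feature: in the pyrandione the chain C2(=O)–C3(quaternary)–C4(=O)–C5=C6–CH2–COCH3 is already complete, and only the enol-ester oxygen O1 keeps the acetonyl CH2 away from C2. O1 makes the two flanks of C3 different (lactone against ketone), so C3 is a true, non-enolisable stereocentre. O1 also forbids a premature Dieckmann closure (four-membered transition state, achiral trione) and is released by alkoxide on demand.
- Forward: pyrone, then palladium-catalysed asymmetric C3-geranylation, then γ-acetylation of the 6-methyl group, then the lactone-to-carbocycle Claisen ring transformation. Separately: phloroglucinol, hexanoyl ketone, para-silyl ether, chromene (pyran ring from prenal), free phenol. The halves are joined last through a Mannich base.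
- Stereochemistry: the single stereocentre (C4 of the trione = C3 of the pyrandione, R) comes from the chiral bisphosphine–palladium catalyst in the geranylation and cannot epimerise afterwards. The (E)-alkene is bought with geraniol.

Key step: step 6

Assumption: the route is written for the ligand antipode that delivers the (R)-quaternary centre in step 4. Triones are drawn in the enol form of the target; "geranyl" means (2E)-3,7-dimethylocta-2,6-dien-1-yl.

**Route**

Step 1
Reactants: 1 ethyl 2-methyl-3-oxobutanoate; 2 N-methoxy-N-methylacetamide
Product: 3 ethyl 2-methyl-3,5-dioxohexanoate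
Conditions: NaH (1.1 equiv), THF, 0 °C; n-BuLi (1.05 equiv), 0 °C; 2 (0.9 equiv), 0 °C to rt; then 1 M HCl
Reagents that add atoms: N-methoxy-N-methylacetamide (2), CC(=O)N(C)OC
Why: γ-acylation of the acetoacetate dianion (Claisen-type acylation at the terminal, more reactive carbanion) by an N-methoxy-N-methylamide, whose chelated tetrahedral adduct prevents over-addition, should give the 3,5-diketo ester.

Step 2
Reactants: 3 ethyl 2-methyl-3,5-dioxohexanoate
Product: 4 4-hydroxy-3,6-dimethyl-2H-pyran-2-one
Conditions: DBU (1.2 equiv), toluene, reflux; then 1 M HCl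
Reagents that add atoms: none
Why: base-mediated enol lactonisation (O-acylation of the C5 enolate by the ester with loss of ethanol) is driven by formation of the conjugated 4-hydroxy-2-pyrone and is the standard closure of 3,5-diketo esters.

Step 3
Reactants: 5 geraniol; 6 methyl chloroformate
Product: 7 geranyl methyl carbonate
Conditions: pyridine (1.5 equiv), CH2Cl2, 0 °C to rt
Reagents that add atoms: methyl chloroformate (6), COC(=O)Cl
Why: carbonate formation from a primary allylic alcohol and a chloroformate is routine and leaves the (E)-alkene untouched.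

Step 4
Reactants: 4 4-hydroxy-3,6-dimethyl-2H-pyran-2-one; 7 geranyl methyl carbonate
Product: 8 (3R)-3-geranyl-3,6-dimethyl-2H-pyran-2,4(3H)-dione
Conditions: 4 (1.1 equiv), 7 (1.0 equiv), Pd2(dba)3·CHCl3 (2.5 mol%), trans-N,N'-bis[2-(diphenylphosphino)benzoyl]cyclohexane-1,2-diamine (7.5 mol%, the enantiomer selected to give (3R)-8), CH2Cl2, 0 °C to rt
Reagents that add atoms: none
Why: in this Tsuji–Trost asymmetric allylic alkylation zerovalent palladium ionises the carbonate to an (E)-π-geranyl complex, CO2 and methoxide, the pyranolate (pKa about 5) attacks the unsubstituted allyl terminus through C3 (any O-geranyl ether re-ionises and funnels to the C-product), and the chiral ligand pocket selects one face of the flat, unsymmetrical pyranolate (lactone flank against C4–O flank) to set the quaternary centre as (R), in line with asymmetric allylations of cyclic β-keto esters and dearomatising allylations of naphthols.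

Step 5
Reactants: 8 (3R)-3-geranyl-3,6-dimethyl-2H-pyran-2,4(3H)-dione; 9 1-acetyl-1H-benzotriazole
Product: 10 (3R)-3-geranyl-3-methyl-6-(2-oxopropyl)-2H-pyran-2,4(3H)-dione
Conditions: LiN(SiMe3)2 (2.2 equiv), THF, −78 °C; 9 (1.1 equiv), −78 to −20 °C; then 1 M HCl
Reagents that add atoms: 1-acetyl-1H-benzotriazole (9), CC(=O)n1nnc2ccccc21
Why: vinylogous deprotonation of the 6-methyl group and C-acylation of the lithium dienolate at the exocyclic carbon by an N-acylbenzotriazole (vinylogous Claisen acylation, as practised on 6-methyl-1,3-dioxin-4-ones) should install the acetonyl chain, the second equivalent of base storing the product as its enolate, while the carbanion cannot reach the lactone carbonyl (four-membered transition state) and C3 has no proton to lose.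

Step 6
Reactants: 10 (3R)-3-geranyl-3-methyl-6-(2-oxopropyl)-2H-pyran-2,4(3H)-dione
Product: 12 (4R)-2-acetyl-4-geranyl-3,5-dihydroxy-4-methylcyclohexa-2,5-dien-1-one, via ring-opened methyl ester 11 (not isolated)
Conditions: NaOMe (3 equiv), MeOH, 0 °C to 60 °C; then 1 M HCl, 0 °C
Reagents that add atoms: none
Why: Methoxide deprotonates the side-chain 1,3-diketone and opens the enol lactone at its acyl carbon (pyrandione C2) to methyl ester 11, whose triketone anion places charge on the acetonyl methylene (flanked by the former C6 ketone and the acetyl); this carbon attacks the ester, methoxide leaves, and deprotonation of the strongly acidic 2-acyl-1,3,5-trione makes the sequence irreversible. The closest known reaction type is the alkoxide-induced recyclisation of 6-(2-oxoalkyl)-4-hydroxy-2-pyrones to acylphloroglucinols, together with the enol-lactone to cyclic 1,3-dione rearrangement, both of which are Dieckmann/Claisen condensations. The six-membered carbocycle closes in a 6-exo-trig mode. No stereocentre is formed: the quaternary carbon from step 4 has no α-hydrogen and is carried through unchanged, and because the former lactone carbonyl rather than the C4 ketone bonds to the acetyl-bearing carbon, the (R) centre of 10 maps onto the (R) centre of 12. The step needs C-acylation by the acetonyl methylene in preference to aldol closure, fragmentation or return to the lactone; only that carbon reaches the ester through a six-membered transition state (the ring-derived CH would need four atoms, the acetyl methyl eight), the blocked C3 rules out an orsellinate-type aldol, the gem-disubstitution favours closure, and relactonisation is reversible whereas the Claisen product is trapped as its salt.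

Step 7
Reactants: 13 phloroglucinol; 14 hexanoyl chloride
Product: 15 1-(2,4,6-trihydroxyphenyl)hexan-1-one
Conditions: AlCl3 (4 equiv), PhNO2, 0 to 60 °C; then ice, 1 M HCl
Reagents that add atoms: hexanoyl chloride (14), CCCCCC(=O)Cl
Why: Friedel–Crafts C-acylation of the threefold-symmetric, highly activated triol should stop at the mono-ketone because the first acyl group deactivates the ring.

Step 8
Reactants: 15 1-(2,4,6-trihydroxyphenyl)hexan-1-one; 16 tert-butyldimethylsilyl chloride
Product: 17 1-[4-(tert-butyldimethylsilyloxy)-2,6-dihydroxyphenyl]hexan-1-one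
Conditions: 16 (1.05 equiv), imidazole (2 equiv), DMF, 0 °C
Reagents that add atoms: tert-butyldimethylsilyl chloride (16), CC(C)(C)[Si](C)(C)Cl
Why: regioselective O-silylation should take the 4-hydroxyl para to the ketone, which is the most acidic and the only one not tied up in a hydrogen bond to the carbonyl.

Step 9
Reactants: 17 1-[4-(tert-butyldimethylsilyloxy)-2,6-dihydroxyphenyl]hexan-1-one; 18 3-methylbut-2-enal
Product: 20 1-[5-(tert-butyldimethylsilyloxy)-7-hydroxy-2,2-dimethyl-2H-chromen-8-yl]hexan-1-one, via dienone 19 (not isolated)
Conditions: ethylenediammonium diacetate (20 mol%), toluene, reflux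
Reagents that add atoms: 3-methylbut-2-enal (18), CC(C)=CC=O
Why: amine-salt-catalysed Knoevenagel-type condensation of the enal at a free ring carbon followed by oxa-6π electrocyclisation of dienone 19 gives the 2H-chromene (formal [3+3] chromene annulation), and because each free carbon is flanked by one free hydroxyl ortho to the ketone and by the silyl ether, the ring oxygen must end up next to the acyl-bearing carbon as the target requires.

Step 10
Reactants: 20 1-[5-(tert-butyldimethylsilyloxy)-7-hydroxy-2,2-dimethyl-2H-chromen-8-yl]hexan-1-one
Product: 21 1-(5,7-dihydroxy-2,2-dimethyl-2H-chromen-8-yl)hexan-1-one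
Conditions: Bu4NF (1.1 equiv), AcOH (1.1 equiv), THF, 0 °C
Reagents that add atoms: none
Why: buffered fluoride desilylation of the aryl silyl ether should free the phenol without touching the chromene alkene or the ketone.

Step 11
Reactants: 12 (4R)-2-acetyl-4-geranyl-3,5-dihydroxy-4-methylcyclohexa-2,5-dien-1-one; 21 1-(5,7-dihydroxy-2,2-dimethyl-2H-chromen-8-yl)hexan-1-one; 22 dimethyl(methylidene)ammonium iodide
Product: 25 (4R)-2-acetyl-4-geranyl-6-[(8-hexanoyl-5,7-dihydroxy-2,2-dimethyl-2H-chromen-6-yl)methyl]-3,5-dihydroxy-4-methylcyclohexa-2,5-dien-1-one, via Mannich base 23 (not isolated), via methylene trione 24 (not isolated)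
Conditions: 22 (1.05 equiv), MeCN, 0 °C to rt; then 21 (1.2 equiv), 60 °C
Reagents that add atoms: dimethyl(methylidene)ammonium iodide (22), C=[N+](C)C.[I-]
Why: Mannich reaction of the enolic trione at its only free ring carbon gives base 23, which on warming loses dimethylamine to the exocyclic enone 24 that is captured by the only free aromatic carbon of 21, flanked by two hydroxyls (Mannich-base elimination followed by Friedel–Crafts-type Michael addition), with the stereocentre untouched.

**Compound list**

1 | ethyl 2-methyl-3-oxobutanoate | CCOC(=O)C(C)C(C)=O | starting material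
2 | N-methoxy-N-methylacetamide | CC(=O)N(C)OC | starting material
3 | ethyl 2-methyl-3,5-dioxohexanoate | CCOC(=O)C(C)C(=O)CC(C)=O | intermediate
4 | 4-hydroxy-3,6-dimethyl-2H-pyran-2-one | CC1=CC(O)=C(C)C(=O)O1 | intermediate
5 | geraniol, (2E)-3,7-dimethylocta-2,6-dien-1-ol | OC/C=C(\C)CCC=C(C)C | starting material
6 | methyl chloroformate | COC(=O)Cl | starting material
7 | geranyl methyl carbonate | COC(=O)OC/C=C(\C)CCC=C(C)C | intermediate
8 | (3R)-3-geranyl-3,6-dimethyl-2H-pyran-2,4(3H)-dione | CC1=CC(=O)[C@@](C)(C/C=C(\C)CCC=C(C)C)C(=O)O1 | intermediate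
9 | 1-acetyl-1H-benzotriazole | CC(=O)n1nnc2ccccc21 | starting material
10 | (3R)-3-geranyl-3-methyl-6-(2-oxopropyl)-2H-pyran-2,4(3H)-dione | CC(=O)CC1=CC(=O)[C@@](C)(C/C=C(\C)CCC=C(C)C)C(=O)O1 | intermediate
11 | methyl (2R)-2-geranyl-2-methyl-3,5,7-trioxooctanoate (not isolated) | COC(=O)[C@](C)(C/C=C(\C)CCC=C(C)C)C(=O)CC(=O)CC(C)=O | intermediate
12 | (4R)-2-acetyl-4-geranyl-3,5-dihydroxy-4-methylcyclohexa-2,5-dien-1-one | O=C1C=C(O)[C@@](C)(C/C=C(\C)CCC=C(C)C)C(O)=C1C(C)=O | intermediate
13 | phloroglucinol (benzene-1,3,5-triol) | Oc1cc(O)cc(O)c1 | starting material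
14 | hexanoyl chloride | CCCCCC(=O)Cl | starting material
15 | 1-(2,4,6-trihydroxyphenyl)hexan-1-one | CCCCCC(=O)c1c(O)cc(O)cc1O | intermediate
16 | tert-butyldimethylsilyl chloride | CC(C)(C)[Si](C)(C)Cl | starting material
17 | 1-[4-(tert-butyldimethylsilyloxy)-2,6-dihydroxyphenyl]hexan-1-one | CCCCCC(=O)c1c(O)cc(O[Si](C)(C)C(C)(C)C)cc1O | intermediate
18 | 3-methylbut-2-enal | CC(C)=CC=O | starting material
19 | 5-(tert-butyldimethylsilyloxy)-2-hexanoyl-3-hydroxy-6-(3-methylbut-2-en-1-ylidene)cyclohexa-2,4-dien-1-one (not isolated) | CCCCCC(=O)C1=C(O)C=C(O[Si](C)(C)C(C)(C)C)C(=CC=C(C)C)C1=O | intermediate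
20 | 1-[5-(tert-butyldimethylsilyloxy)-7-hydroxy-2,2-dimethyl-2H-chromen-8-yl]hexan-1-one | CCCCCC(=O)c1c(O)cc(O[Si](C)(C)C(C)(C)C)c2c1OC(C)(C)C=C2 | intermediate
21 | 1-(5,7-dihydroxy-2,2-dimethyl-2H-chromen-8-yl)hexan-1-one | CCCCCC(=O)c1c(O)cc(O)c2c1OC(C)(C)C=C2 | intermediate
22 | dimethyl(methylidene)ammonium iodide | C=[N+](C)C.[I-] | starting material
23 | (4R)-2-acetyl-6-[(dimethylamino)methyl]-4-geranyl-3,5-dihydroxy-4-methylcyclohexa-2,5-dien-1-one (not isolated) | CN(C)CC1=C(O)[C@@](C)(C/C=C(\C)CCC=C(C)C)C(O)=C(C(C)=O)C1=O | intermediate
24 | (4S)-2-acetyl-4-geranyl-3-hydroxy-4-methyl-6-methylidenecyclohex-2-ene-1,5-dione (not isolated; same spatial arrangement as 12, the descriptor changes by priority only) | C=C1C(=O)[C@@](C)(C/C=C(\C)CCC=C(C)C)C(O)=C(C(C)=O)C1=O | intermediate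
25 | (4R)-2-acetyl-4-geranyl-6-[(8-hexanoyl-5,7-dihydroxy-2,2-dimethyl-2H-chromen-6-yl)methyl]-3,5-dihydroxy-4-methylcyclohexa-2,5-dien-1-one | CCCCCC(=O)c1c(O)c(CC2=C(O)[C@@](C)(C/C=C(\C)CCC=C(C)C)C(O)=C(C(C)=O)C2=O)c(O)c2c1OC(C)(C)C=C2 | target

**Count and risks**

Total steps: 11. Longest linear sequence: 6 steps (steps 1, 2, 4, 5, 6 and 11).

Steps most likely to fail:

Step 4. The chiral pocket may discriminate poorly between the two faces of the flat pyranolate. The (E)-π-geranyl complex may also leak to neryl or branched products by π–σ–π isomerisation, or the reaction may stall at the O-geranyl ether. The fallback sets the centre with a stoichiometric auxiliary on an acyclic β-keto ester and then builds the lactone ring around it; it sets out from 1 and comes back at 8. Condensation of 1 with tert-butyl D-valinate (cat. TsOH, benzene, reflux, water removal) should give the chiral enamino ester ethyl (2Z)-3-{[(2R)-1-tert-butoxy-3-methyl-1-oxobutan-2-yl]amino}-2-methylbut-2-enoate F1. Deprotonation with LiN(i-Pr)2 and alkylation of the chelated lithio-enamine with geranyl bromide follows, in THF or in toluene with HMPA, whichever medium gives the (R) sense. Mild acid hydrolysis (aqueous AcOH, NaOAc) should then give ethyl (2R)-2-geranyl-2-methyl-3-oxobutanoate F2 and return the amino ester. The kinetic methyl-ketone enolate of F2 (LiN(SiMe3)2, THF, −78 °C) is acylated with 9 to ethyl (2R)-2-geranyl-2-methyl-3,5-dioxohexanoate F3. DBU in refluxing toluene with removal of ethanol should close the enol lactone to 8.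

Step 6. The cascade may stall at the ring-opened ester because Claisen closure onto the neopentyl-type ester is slow. Methoxide may then cleave the non-enolisable β-keto ester by retro-Claisen fragmentation, or the material may simply return to the lactone. The fallback separates ring opening from ring closure and uses a more electrophilic acyl donor with Lewis-acid templating; it sets out from 10 and comes back at 12. Thiophenol and Et3N in CH2Cl2 should open the enol lactone to S-phenyl (2R)-2-geranyl-2-methyl-3,5,7-trioxooctanethioate F4, isolated as the neutral triketone. Soft enolisation (MgBr2·OEt2, i-Pr2NEt, CH2Cl2, rt) should then make the magnesium-chelated side-chain diketonate acylate the thioester, closing the same bond and giving 12 after an acid wash.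

Step 11. Retro-Mannich exchange may scramble the one-carbon unit and give symmetrical dimers. The transient methylene trione may also be captured within the same molecule by the proximal geranyl alkene before the chromene arrives. The fallback reverses the roles of the partners so that the electrophile is generated on the chromene; it sets out from 21 and comes back at 25. Aminomethylation of 21 with 22 (MeCN, rt, then NaHCO3 wash) should give 1-{6-[(dimethylamino)methyl]-5,7-dihydroxy-2,2-dimethyl-2H-chromen-8-yl}hexan-1-one F5. Heating F5 with 12 (toluene, 80 °C) should generate the ortho-quinone methide on the chromene side, which the trione enol of 12 captures at its only free carbon to give 25.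

Further compounds
F1 | step 4 | ethyl (2Z)-3-{[(2R)-1-tert-butoxy-3-methyl-1-oxobutan-2-yl]amino}-2-methylbut-2-enoate | CCOC(=O)/C(C)=C(/C)N[C@H](C(C)C)C(=O)OC(C)(C)C
F2 | step 4 | ethyl (2R)-2-geranyl-2-methyl-3-oxobutanoate | CCOC(=O)[C@](C)(C/C=C(\C)CCC=C(C)C)C(C)=O
F3 | step 4 | ethyl (2R)-2-geranyl-2-methyl-3,5-dioxohexanoate | CCOC(=O)[C@](C)(C/C=C(\C)CCC=C(C)C)C(=O)CC(C)=O
F4 | step 6 | S-phenyl (2R)-2-geranyl-2-methyl-3,5,7-trioxooctanethioate | CC(=O)CC(=O)CC(=O)[C@@](C)(C/C=C(\C)CCC=C(C)C)C(=O)Sc1ccccc1
F5 | step 11 | 1-{6-[(dimethylamino)methyl]-5,7-dihydroxy-2,2-dimethyl-2H-chromen-8-yl}hexan-1-one | CCCCCC(=O)c1c(O)c(CN(C)C)c(O)c2c1OC(C)(C)C=C2
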